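The target's C13–C15 bond is formed by a one-pot hydroboration/B-alkyl Suzuki–Miyaura coupling of two fully elaborated halves. The route has 17 steps with a longest linear sequence of 8, and is a proposal that has not been run.

Everything rests on one cut, between C13 of the (12Z)-trisubstituted alkene C12=C13(CH3) and methylene C15, the start of the three-carbon tether to stereocentre C18 (numbering: furan C1–C4, chain C5–C20 with methyls C9, C14, C19, lactone ring C21–C24, hydroxymethyl C25). C15 is hidden in a terminal vinyl group, so one operation, anti-Markovnikov hydroboration with 9-BBN and B-alkyl Suzuki–Miyaura coupling, joins the complete enol-lactone half 31, bearing the 18R centre and the (20E)-alkylidenebutenolide ring, to the furan-bearing (Z)-2-iodoalkene 16 with retention of the C12=C13 geometry. Alkene 31 comes from an erythro-selective vinylogous aldol addition and anti-elimination, iodide 16 from a Johnson–Claisen rearrangement and an iodo-Wittig olefination.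

Key step: step 16

Remark on the chemistry: the structure is read as 7E, 12Z, 18R and 20E, the last meaning that the C18 side chain lies cis to ring C22–H and anti to the ring oxygen; the route is planned for exactly this isomer.

**Furan-bearing half (steps 1–6)**

Step 1
Reactants: 1 3-bromofuran; 2 oxetane
Product: 4 3-(furan-3-yl)propan-1-ol, via furan-3-yllithium 3 (not isolated)
Conditions: n-BuLi, THF, −78 °C; then oxetane, BF3·OEt2, −78 °C; aq. NH4Cl
Reagents that add atoms: none
Why: Bromine–lithium exchange at −78 °C should give the 3-lithiofuran without isomerisation to the 2-lithio species, and the BF3-activated oxetane is opened by the aryllithium at that temperature (Lewis-acid-promoted oxetane opening by an organolithium).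

Step 2
Reactants: 4 3-(furan-3-yl)propan-1-ol
Product: 5 3-(furan-3-yl)propanal
Conditions: Dess–Martin periodinane, NaHCO3, CH2Cl2, 0 °C → rt
Reagents that add atoms: none
Why: Buffered Dess–Martin oxidation should stop at the aldehyde and leave the acid-sensitive furan untouched.

Step 3
Reactants: 5 3-(furan-3-yl)propanal; 6 isopropenylmagnesium bromide
Product: 7 (3RS)-5-(furan-3-yl)-2-methylpent-1-en-3-ol
Conditions: THF, −78 → 0 °C; aq. NH4Cl
Reagents that add atoms: none
Why: Grignard 1,2-addition gives the 2-methylallylic alcohol needed for the Claisen step; the carbinol centre is racemic on purpose because it is consumed in step 4.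

Step 4
Reactants: 7 (3RS)-5-(furan-3-yl)-2-methylpent-1-en-3-ol; 8 triethyl orthoacetate
Product: 10 ethyl (4E)-7-(furan-3-yl)-4-methylhept-4-enoate, via ketene acetal 9 (not isolated)
Conditions: MeC(OEt)3 (excess), EtCO2H (cat.), 140 °C, EtOH distilled off
Reagents that add atoms: none
Why: Johnson–Claisen rearrangement through a chair transition state with the 2-(furan-3-yl)ethyl group equatorial should set the 7E trisubstituted alkene and add the two-carbon ester arm in one operation.

Step 5
Reactants: 10 ethyl (4E)-7-(furan-3-yl)-4-methylhept-4-enoate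
Product: 11 (4E)-7-(furan-3-yl)-4-methylhept-4-enal
Conditions: i-Bu2AlH (1.05 equiv), CH2Cl2, −78 °C; MeOH, aq. potassium sodium tartrate
Reagents that add atoms: none
Why: Partial reduction of the ester at −78 °C stops at the aluminium hemiacetal, which should release the aldehyde on work-up.

Step 6
Reactants: 11 (4E)-7-(furan-3-yl)-4-methylhept-4-enal; 12 ethyltriphenylphosphonium iodide
Product: 16 3-[(3E,7Z)-8-iodo-4-methylnona-3,7-dien-1-yl]furan, via ethylidenetriphenylphosphorane 13 (not isolated), via (1-iodoethyl)triphenylphosphonium iodide 14 (not isolated), via (1-iodoethylidene)triphenylphosphorane 15 (not isolated)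
Conditions: 12, n-BuLi, THF, 0 °C → rt; I2, −78 °C; NaN(SiMe3)2, −20 °C; then 11, −78 → −20 °C
Reagents that add atoms: iodine, [I][I]
Why: The non-stabilised α-iodo ylide reacts with the aldehyde under kinetic control (Stork–Zhao-type iodo-Wittig olefination) and should give the (Z)-2-iodoalk-2-ene, iodine cis to the chain, which is the geometry the coupling needs.

**Silyloxyfuran (steps 7–10)**

Step 7
Reactants: 17 allyl acrylate
Product: 18 allyl 2-(hydroxymethyl)acrylate
Conditions: aq. formaldehyde, DABCO (1 equiv), 1,4-dioxane/H2O, rt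
Reagents that add atoms: formaldehyde, C=O
Why: Morita–Baylis–Hillman reaction of an acrylate with formaldehyde should place the future C25 hydroxymethyl group on the α-carbon.

Step 8
Reactants: 18 allyl 2-(hydroxymethyl)acrylate
Product: 19 allyl 2-({[tert-butyl(dimethyl)silyl]oxy}methyl)acrylate
Conditions: TBSCl, imidazole, CH2Cl2, 0 °C → rt
Reagents that add atoms: tert-butyl(chloro)dimethylsilane, CC(C)(C)[Si](C)(C)Cl
Why: Standard silylation protects the primary alcohol for the metathesis, enolisation, triflation and coupling steps.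

Step 9
Reactants: 19 allyl 2-({[tert-butyl(dimethyl)silyl]oxy}methyl)acrylate
Product: 20 3-({[tert-butyl(dimethyl)silyl]oxy}methyl)furan-2(5H)-one
Conditions: (H2IMes)(PCy3)Cl2Ru=CHPh (second-generation Grubbs catalyst, 5 mol%), toluene (0.01 M), 80 °C
Reagents that add atoms: none
Why: Ring-closing metathesis of an allyl acrylate, driven by loss of ethene, should close the five-membered butenolide with the substituent on the α-carbon.

Step 10
Reactants: 20 3-({[tert-butyl(dimethyl)silyl]oxy}methyl)furan-2(5H)-one
Product: 21 tert-butyl(dimethyl){[2-(trimethylsilyloxy)furan-3-yl]methoxy}silane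
Conditions: Me3SiOTf, Et3N, CH2Cl2, 0 °C; pentane extraction, used directly
Reagents that add atoms: trimethylsilyl trifluoromethanesulfonate, C[Si](C)(C)OS(=O)(=O)C(F)(F)F
Why: Soft enolisation (O-silylation, then γ-deprotonation by the amine) should give the aromatic 2-silyloxyfuran, whose free C5 is the latent C21 nucleophile.

**Aldehyde with the C18 stereocentre (steps 11–13)**

Step 11
Reactants: 22 (4S)-4-benzyl-3-propanoyl-1,3-oxazolidin-2-one; 23 allyl iodide
Product: 25 (4S)-4-benzyl-3-[(2R)-2-methylpent-4-enoyl]-1,3-oxazolidin-2-one, via sodium Z-enolate 24 (not isolated)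
Conditions: NaN(SiMe3)2, THF, −78 °C; then allyl iodide, −78 → −45 °C
Reagents that add atoms: none
Why: Evans asymmetric alkylation: the chelated Z-enolate is attacked on the face opposite the benzyl group, which should set the future C18 centre as R.

Step 12
Reactants: 25 (4S)-4-benzyl-3-[(2R)-2-methylpent-4-enoyl]-1,3-oxazolidin-2-one
Product: 26 (2R)-2-methylpent-4-en-1-ol
Conditions: LiBH4, Et2O, H2O (1 equiv), 0 °C
Reagents that add atoms: none
Why: Hydride attacks the exocyclic imide carbonyl, so reductive cleavage should release the alcohol and the recoverable auxiliary without touching the stereocentre.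

Step 13
Reactants: 26 (2R)-2-methylpent-4-en-1-ol
Product: 27 (2R)-2-methylpent-4-enal
Conditions: Dess–Martin periodinane, NaHCO3, CH2Cl2, 0 °C; filtered through silica, used at once in solution
Reagents that add atoms: none
Why: Buffered Dess–Martin oxidation is non-epimerising, and immediate use in solution avoids loss or racemisation of the volatile α-branched aldehyde.

**Assembly of the enol-lactone half, coupling and deprotection (steps 14–17)**

Step 14
Reactants: 27 (2R)-2-methylpent-4-enal; 21 tert-butyl(dimethyl){[2-(trimethylsilyloxy)furan-3-yl]methoxy}silane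
Product: 29 (5R)-3-({[tert-butyl(dimethyl)silyl]oxy}methyl)-5-[(1S,2R)-1-hydroxy-2-methylpent-4-en-1-yl]furan-2(5H)-one, via trimethylsilyl ether 28 (not isolated)
Conditions: Bu4NF (0.1 equiv), THF, −78 °C; then aq. citric acid, 0 °C
Reagents that add atoms: none
Why: Fluoride frees the furan-2-olate, whose γ-carbon (C21) adds to the aldehyde through an open transition state (fluoride-promoted vinylogous Mukaiyama aldol addition) that should favour the erythro relation between C20–OH and the ring oxygen on C21, the Lewis-acid mode being threo-selective; the sense relative to C18 is immaterial, since 29 and its (5S,1'R) erythro companion converge in step 15.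

Step 15
Reactants: 29 (5R)-3-({[tert-butyl(dimethyl)silyl]oxy}methyl)-5-[(1S,2R)-1-hydroxy-2-methylpent-4-en-1-yl]furan-2(5H)-one
Product: 31 (5E)-3-({[tert-butyl(dimethyl)silyl]oxy}methyl)-5-[(2R)-2-methylpent-4-en-1-ylidene]furan-2(5H)-one, via triflate 30 (not isolated)
Conditions: Tf2O (1.2 equiv), pyridine (5 equiv), CH2Cl2, −78 → 0 °C
Reagents that add atoms: none
Why: Triflation and pyridine-mediated anti-periplanar loss of H21 and triflate (stereospecific anti-elimination of a γ-(α-hydroxyalkyl)butenolide) should translate the erythro configuration into the 20E alkene, the C18 chain ending cis to ring C22–H, while C18 itself is untouched.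

Step 16
Reactants: 31 (5E)-3-({[tert-butyl(dimethyl)silyl]oxy}methyl)-5-[(2R)-2-methylpent-4-en-1-ylidene]furan-2(5H)-one; 16 3-[(3E,7Z)-8-iodo-4-methylnona-3,7-dien-1-yl]furan
Product: 33 (5E)-3-({[tert-butyl(dimethyl)silyl]oxy}methyl)-5-[(2R,6Z,10E)-13-(furan-3-yl)-2,6,10-trimethyltrideca-6,10-dien-1-ylidene]furan-2(5H)-one, via B-alkyl-9-BBN 32 (not isolated)
Conditions: 31 (1.3 equiv), 9-BBN-H (0.5 M in THF), 0 °C → rt; then H2O, 16, PdCl2(dppf)·CH2Cl2 (5 mol%), AsPh3 (10 mol%), Cs2CO3 (3 equiv), DMF/THF, rt, dark
Reagents that add atoms: none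
Why: 9-BBN-H adds syn across the only monosubstituted alkene (C15=C16) of 31 with boron on terminal C15, giving alkylborane 32; base turns it into the borate, which transfers the primary alkyl group to the alkenylpalladium iodide formed by oxidative addition of the C13–I bond of 16 to zerovalent palladium, and reductive elimination makes the C13–C15 bond. The closest known reaction type is the B-alkyl Suzuki–Miyaura coupling of (Z)-2-iodoalk-2-enes with 9-BBN adducts of terminal alkenes, an established way to build Z-trisubstituted methyl-branched alkenes. No ring is closed and no stereocentre is created: the 12Z geometry is copied from 16 because oxidative addition and reductive elimination proceed with retention at sp2 carbon, and C18 lies three bonds from the reacting carbon. The step needs chemoselective hydroboration of the terminal alkene over the conjugated, trisubstituted C20=C21 and C22=C23 alkenes and the lactone carbonyl, which the bulk and low hydridic reactivity of 9-BBN should secure. It also needs the base-labile 20E enol lactone to survive, for which room temperature, carbonate with little water, a chelating ligand that speeds reductive elimination, and exclusion of light are chosen. The furan, the 7E alkene and the silyl ether should be inert.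

Step 17
Reactants: 33 (5E)-3-({[tert-butyl(dimethyl)silyl]oxy}methyl)-5-[(2R,6Z,10E)-13-(furan-3-yl)-2,6,10-trimethyltrideca-6,10-dien-1-ylidene]furan-2(5H)-one
Product: 34 (5E)-5-[(2R,6Z,10E)-13-(furan-3-yl)-2,6,10-trimethyltrideca-6,10-dien-1-ylidene]-3-(hydroxymethyl)furan-2(5H)-one
Conditions: HF·pyridine, pyridine, THF, 0 °C → rt
Reagents that add atoms: none
Why: Buffered fluoride cleaves the primary silyl ether under conditions that are neither basic enough to open or isomerise the enol lactone nor acidic enough to harm the furan.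

**Compound list**

1 | 3-bromofuran | Brc1ccoc1 | starting material
2 | oxetane | C1COC1 | starting material
3 | furan-3-yllithium | [Li]c1ccoc1 | intermediate
4 | 3-(furan-3-yl)propan-1-ol | OCCCc1ccoc1 | intermediate
5 | 3-(furan-3-yl)propanal | O=CCCc1ccoc1 | intermediate
6 | isopropenylmagnesium bromide | CC(=C)[Mg]Br | starting material
7 | (3RS)-5-(furan-3-yl)-2-methylpent-1-en-3-ol | C=C(C)C(O)CCc1ccoc1 | intermediate
8 | triethyl orthoacetate | CC(OCC)(OCC)OCC | starting material
9 | 3-{3-[(1-ethoxyethenyl)oxy]-4-methylpent-4-en-1-yl}furan (ketene acetal) | C=C(OCC)OC(CCc1ccoc1)C(C)=C | intermediate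
10 | ethyl (4E)-7-(furan-3-yl)-4-methylhept-4-enoate | CCOC(=O)CC/C(C)=C/CCc1ccoc1 | intermediate
11 | (4E)-7-(furan-3-yl)-4-methylhept-4-enal | O=CCC/C(C)=C/CCc1ccoc1 | intermediate
12 | ethyltriphenylphosphonium iodide | CC[P+](c1ccccc1)(c1ccccc1)c1ccccc1.[I-] | starting material
13 | ethylidenetriphenylphosphorane | CC=P(c1ccccc1)(c1ccccc1)c1ccccc1 | intermediate
14 | (1-iodoethyl)triphenylphosphonium iodide | CC(I)[P+](c1ccccc1)(c1ccccc1)c1ccccc1.[I-] | intermediate
15 | (1-iodoethylidene)triphenylphosphorane | CC(I)=P(c1ccccc1)(c1ccccc1)c1ccccc1 | intermediate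
16 | 3-[(3E,7Z)-8-iodo-4-methylnona-3,7-dien-1-yl]furan | C/C(I)=C/CC/C(C)=C/CCc1ccoc1 | intermediate
17 | allyl acrylate | C=CCOC(=O)C=C | starting material
18 | allyl 2-(hydroxymethyl)acrylate | C=CCOC(=O)C(=C)CO | intermediate
19 | allyl 2-({[tert-butyl(dimethyl)silyl]oxy}methyl)acrylate | C=CCOC(=O)C(=C)CO[Si](C)(C)C(C)(C)C | intermediate
20 | 3-({[tert-butyl(dimethyl)silyl]oxy}methyl)furan-2(5H)-one | O=C1OCC=C1CO[Si](C)(C)C(C)(C)C | intermediate
21 | tert-butyl(dimethyl){[2-(trimethylsilyloxy)furan-3-yl]methoxy}silane | C[Si](C)(C)Oc1occc1CO[Si](C)(C)C(C)(C)C | intermediate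
22 | (4S)-4-benzyl-3-propanoyl-1,3-oxazolidin-2-one | CCC(=O)N1[C@@H](Cc2ccccc2)COC1=O | starting material
23 | allyl iodide | C=CCI | starting material
24 | sodium (Z)-enolate of 22 | C/C=C(\[O-])N1[C@@H](Cc2ccccc2)COC1=O.[Na+] | intermediate
25 | (4S)-4-benzyl-3-[(2R)-2-methylpent-4-enoyl]-1,3-oxazolidin-2-one | C=CC[C@@H](C)C(=O)N1[C@@H](Cc2ccccc2)COC1=O | intermediate
26 | (2R)-2-methylpent-4-en-1-ol | C=CC[C@@H](C)CO | intermediate
27 | (2R)-2-methylpent-4-enal | C=CC[C@@H](C)C=O | intermediate
28 | (5R)-3-({[tert-butyl(dimethyl)silyl]oxy}methyl)-5-[(1S,2R)-2-methyl-1-(trimethylsilyloxy)pent-4-en-1-yl]furan-2(5H)-one | C=CC[C@@H](C)[C@H](O[Si](C)(C)C)[C@@H]1OC(=O)C(CO[Si](C)(C)C(C)(C)C)=C1 | intermediate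
29 | (5R)-3-({[tert-butyl(dimethyl)silyl]oxy}methyl)-5-[(1S,2R)-1-hydroxy-2-methylpent-4-en-1-yl]furan-2(5H)-one (erythro) | C=CC[C@@H](C)[C@H](O)[C@@H]1OC(=O)C(CO[Si](C)(C)C(C)(C)C)=C1 | intermediate
30 | trifluoromethanesulfonate of 29 | C=CC[C@@H](C)[C@H](OS(=O)(=O)C(F)(F)F)[C@@H]1OC(=O)C(CO[Si](C)(C)C(C)(C)C)=C1 | intermediate
31 | (5E)-3-({[tert-butyl(dimethyl)silyl]oxy}methyl)-5-[(2R)-2-methylpent-4-en-1-ylidene]furan-2(5H)-one | C=CC[C@@H](C)/C=C1\C=C(CO[Si](C)(C)C(C)(C)C)C(=O)O1 | intermediate
32 | (5E)-5-[(2R)-5-(9-borabicyclo[3.3.1]nonan-9-yl)-2-methylpentylidene]-3-({[tert-butyl(dimethyl)silyl]oxy}methyl)furan-2(5H)-one | C1CC2CCCC(C1)B2CCC[C@@H](C)/C=C1\C=C(CO[Si](C)(C)C(C)(C)C)C(=O)O1 | intermediate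
33 | (5E)-3-({[tert-butyl(dimethyl)silyl]oxy}methyl)-5-[(2R,6Z,10E)-13-(furan-3-yl)-2,6,10-trimethyltrideca-6,10-dien-1-ylidene]furan-2(5H)-one | C/C(=C/CC/C(C)=C/CCc1ccoc1)CCC[C@@H](C)/C=C1\C=C(CO[Si](C)(C)C(C)(C)C)C(=O)O1 | intermediate
34 | (5E)-5-[(2R,6Z,10E)-13-(furan-3-yl)-2,6,10-trimethyltrideca-6,10-dien-1-ylidene]-3-(hydroxymethyl)furan-2(5H)-one | C/C(=C/CC/C(C)=C/CCc1ccoc1)CCC[C@@H](C)/C=C1\C=C(CO)C(=O)O1 | target

**Step count and risks**

Total step count: 17. Longest linear sequence: 8 steps (steps 7–10 and 14–17; the branch through steps 1–6, 16 and 17 is equally long).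

Steps most likely to fail:

Step 16 (key step). The risks are hydrolytic opening of the enol lactone by aqueous carbonate, isomerisation of the 20E alkene to the more stable 20Z form by nucleophilic ligands or palladium hydride, and competing reduction of the lactone by the borane. The fallback moves the fragment union ahead of the lactone chemistry. Setting out from 26, hydroboration with 9-BBN-H (2.2 equiv, the first equivalent being taken up by the hydroxyl group) would give the bis-boron species 9-{[(2R)-5-(9-borabicyclo[3.3.1]nonan-9-yl)-2-methylpentyl]oxy}-9-borabicyclo[3.3.1]nonane F1, which is coupled with 16 under the same PdCl2(dppf)/Cs2CO3 conditions to the dienol (2R,6Z,10E)-13-(furan-3-yl)-2,6,10-trimethyltrideca-6,10-dien-1-ol F2. Dess–Martin oxidation would give the dienal (2R,6Z,10E)-13-(furan-3-yl)-2,6,10-trimethyltrideca-6,10-dienal F3, and fluoride-promoted addition of 21 would lead through the aldol trimethylsilyl ether F4 to the erythro aldol adduct F5. Tf2O/pyridine would then convert F5 through the aldol triflate F6 into 33, where the route is rejoined. In this order the sensitive 20E enol lactone meets neither borane, palladium nor aqueous base.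

Step 14. The risks are insufficient erythro selectivity, which the stereospecific elimination would pass on as the 20Z alkene, and base-induced epimerisation of the aldehyde at C18. The fallback replaces kinetic control by thermodynamic correction. Setting out from 27 and 21, the BF3·OEt2-promoted vinylogous Mukaiyama aldol addition (CH2Cl2, −78 °C), which favours the threo series and keeps the aldehyde away from base, would give the threo adduct (5S)-3-({[tert-butyl(dimethyl)silyl]oxy}methyl)-5-[(1S,2R)-1-hydroxy-2-methylpent-4-en-1-yl]furan-2(5H)-one F7. Epimerisation of its acidic γ-position C21 through the furanolate (Et3N, cat. DMAP, CH2Cl2, rt) would equilibrate F7 with 29, which is separated by chromatography while recovered F7 is resubmitted; the route is rejoined at 29.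

Step 15. The risks are loss of stereospecificity, because the acidic C21–H opens an E1cB path through the planar furanolate that leads to the 20Z isomer, and E-to-Z isomerisation during work-up. The fallback gives up the stereospecific elimination and controls the geometry by separation and photochemical recycling. Setting out from 29 (or any erythro/threo mixture), mesylation (MsCl, Et3N, CH2Cl2, 0 °C) to the mesylate F8 and elimination with DBU would give 31 together with its 20Z isomer (5Z)-3-({[tert-butyl(dimethyl)silyl]oxy}methyl)-5-[(2R)-2-methylpent-4-en-1-ylidene]furan-2(5H)-one F9. The two are separated on silica, and F9 is irradiated (350 nm, benzene, benzophenone sensitiser) to a photostationary mixture from which more 31 is separated and the rest recycled; the route is rejoined at 31.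

**Further compounds**

F1 | step 16 | 9-{[(2R)-5-(9-borabicyclo[3.3.1]nonan-9-yl)-2-methylpentyl]oxy}-9-borabicyclo[3.3.1]nonane | C1CC2CCCC(C1)B2CCC[C@@H](C)COB1C2CCCC1CCC2
F2 | step 16 | (2R,6Z,10E)-13-(furan-3-yl)-2,6,10-trimethyltrideca-6,10-dien-1-ol | C/C(=C/CC/C(C)=C/CCc1ccoc1)CCC[C@@H](C)CO
F3 | step 16 | (2R,6Z,10E)-13-(furan-3-yl)-2,6,10-trimethyltrideca-6,10-dienal | C/C(=C/CC/C(C)=C/CCc1ccoc1)CCC[C@@H](C)C=O
F4 | step 16 | (5R)-3-({[tert-butyl(dimethyl)silyl]oxy}methyl)-5-[(1S,2R,6Z,10E)-13-(furan-3-yl)-2,6,10-trimethyl-1-(trimethylsilyloxy)trideca-6,10-dien-1-yl]furan-2(5H)-one | C/C(=C/CC/C(C)=C/CCc1ccoc1)CCC[C@@H](C)[C@H](O[Si](C)(C)C)[C@@H]1OC(=O)C(CO[Si](C)(C)C(C)(C)C)=C1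
F5 | step 16 | (5R)-3-({[tert-butyl(dimethyl)silyl]oxy}methyl)-5-[(1S,2R,6Z,10E)-13-(furan-3-yl)-1-hydroxy-2,6,10-trimethyltrideca-6,10-dien-1-yl]furan-2(5H)-one | C/C(=C/CC/C(C)=C/CCc1ccoc1)CCC[C@@H](C)[C@H](O)[C@@H]1OC(=O)C(CO[Si](C)(C)C(C)(C)C)=C1
F6 | step 16 | trifluoromethanesulfonate of F5 | C/C(=C/CC/C(C)=C/CCc1ccoc1)CCC[C@@H](C)[C@H](OS(=O)(=O)C(F)(F)F)[C@@H]1OC(=O)C(CO[Si](C)(C)C(C)(C)C)=C1
F7 | step 14 | (5S)-3-({[tert-butyl(dimethyl)silyl]oxy}methyl)-5-[(1S,2R)-1-hydroxy-2-methylpent-4-en-1-yl]furan-2(5H)-one | C=CC[C@@H](C)[C@H](O)[C@H]1OC(=O)C(CO[Si](C)(C)C(C)(C)C)=C1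
F8 | step 15 | methanesulfonate of 29 | C=CC[C@@H](C)[C@H](OS(C)(=O)=O)[C@@H]1OC(=O)C(CO[Si](C)(C)C(C)(C)C)=C1
F9 | step 15 | (5Z)-3-({[tert-butyl(dimethyl)silyl]oxy}methyl)-5-[(2R)-2-methylpent-4-en-1-ylidene]furan-2(5H)-one | C=CC[C@@H](C)/C=C1/C=C(CO[Si](C)(C)C(C)(C)C)C(=O)O1
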